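**Retrosynthetic overview**

1. Target (locants follow longipinane numbering: C1 ring-B ketone, C2=C3, cyclobutane C4/C5/C10/C11, C6 = C(CH3)2, C7 = angelate carbon, C8 = CH2, C9 = isovalerate carbon) ⇒ two esterifications of a 7,9-anti diol; C9–OH by hydroxyl-directed reduction, C7–OH by ligand-controlled conjugate borylation of a tricyclic bis-enone.
2. Cyclobutane bond C10–C11 ⇒ 4-exo opening of a ring-B epoxide by the C9-ketone dienolate in a cis-fused bicyclo[5.4.0] enone; the ring-B enone follows by oxidation and dehydrogenation.
3. Seven-membered ring (C4, C5, C6, C7, C8, C9, C10) ⇒ not closed directly: a six-membered ring A (C4, C5, C7, C8, C9, C10) carrying a gem-dimethylcyclopropane across C5–C7 is enlarged by scission of the C5–C7 bond, which inserts C6.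
4. Ring A ⇒ Diels–Alder of (R)-4-methylcyclohex-2-enone (ring B) with a 1-methoxy-3-silyloxypentadiene, then sulfonium-ylide cyclopropanation; order of ring formation: B, A (six-membered), cyclopropane, A (seven-membered), cyclobutane.
5. Enabling feature: the C5–C7 bond of ring A is α to the C11 carbonyl of ring B and β to the C9 carbonyl (1,5-dioxygen pattern C11/C9), so once C6 bridges it as a cyclopropane, the C8=C9 enolate opens it by strain-driven retro-Michael fragmentation.

Key step: step 8

Remark: atoms of intermediates are referred to by the target locants they become; the C10 methyl stereocentre of 7–15 is inconsequential (it is erased in step 12) and is left undefined from 11 onwards.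

**Route**

Step 1
Reactants: 1 4-methylcyclohexanone
Product: 2 (R)-trimethyl[(4-methylcyclohex-1-en-1-yl)oxy]silane
Conditions: (S,S)-bis(1-phenylethyl)amine, n-BuLi, Me3SiCl (internal quench), THF, −78 °C
Reagents that add atoms: chlorotrimethylsilane C[Si](C)(C)Cl
Why: Enantioselective deprotonation of the prochiral ketone by a C2-symmetric chiral lithium amide with in situ silylation (asymmetric desymmetrisation) should give the R enol ether, the stereocentre (later C3) being set by the base's choice between the enantiotopic axial α-hydrogens.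

Step 2
Reactants: 2 (R)-trimethyl[(4-methylcyclohex-1-en-1-yl)oxy]silane
Product: 3 (R)-4-methylcyclohex-2-en-1-one
Conditions: Pd(OAc)2 (10 mol%), O2 (1 atm), DMSO, 25 °C
Reagents that add atoms: none
Why: Saegusa–Ito oxidation (palladium enolate, β-hydride elimination) converts the silyl enol ether regiospecifically into the enone and leaves the remote methyl stereocentre untouched.

Step 3
Reactants: 4 (E)-4-methoxybut-3-en-2-one
Product: 5 (E)-1-methoxypent-1-en-3-one
Conditions: LiN(i-Pr)2, THF, −78 °C; MeI, −78 to 0 °C
Reagents that add atoms: iodomethane CI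
Why: Kinetic α′-deprotonation of the vinylogous ester followed by C-methylation (enolate alkylation) gives the ethyl ketone that later supplies C10 with its methyl group.

Step 4
Reactants: 5 (E)-1-methoxypent-1-en-3-one
Product: 6 (1E,3Z)-3-(tert-butyldimethylsilyloxy)-1-methoxypenta-1,3-diene
Conditions: t-BuMe2SiOTf, Et3N, Et2O, 0 °C
Reagents that add atoms: tert-butyldimethylsilyl trifluoromethanesulfonate CC(C)(C)[Si](C)(C)OS(=O)(=O)C(F)(F)F
Why: Soft enolisation with O-silylation gives the 1-methoxy-3-silyloxy diene, the amine/silyl triflate protocol favouring the Z enol ether of an ethyl ketone.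

Step 5
Reactants: 3 (R)-4-methylcyclohex-2-en-1-one; 6 (1E,3Z)-3-(tert-butyldimethylsilyloxy)-1-methoxypenta-1,3-diene
Product: 7 cis-fused endo adduct 6-(tert-butyldimethylsilyloxy)-8-methoxy-4,5-dimethyl-3,4,4a,5,8,8a-hexahydronaphthalen-1(2H)-one
Conditions: neat, 12 kbar, 25 °C
Reagents that add atoms: none
Why: Diels–Alder cycloaddition in which the nucleophilic methyl-bearing diene terminus bonds to the enone β-carbon (C10–C4) and the methoxy terminus to the α-carbon (C7–C5), the diene adding anti to the ring methyl group (sets C4) and suprafacially (cis ring fusion).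

Step 6
Reactants: 7 cis-fused endo adduct
Product: 8 6-(tert-butyldimethylsilyloxy)-4,5-dimethyl-3,4,4a,5-tetrahydronaphthalen-1(2H)-one (C8=C8a and C6=C7 double bonds)
Conditions: DBU, CH2Cl2, 25 °C
Reagents that add atoms: none
Why: E1cB elimination of methanol through the ring-B enolate installs the C5=C7 bond in conjugation with the C11 ketone while the C9 oxygen stays masked as the silyl enol ether, so no acidic methylene lies between two carbonyl groups.

Step 7
Reactants: 8 silyloxy dienone
Product: 9 gem-dimethylcyclopropane across C8–C8a of 8 with the silyl enol ether retained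
Conditions: i-PrSPh2 BF4, LiN(i-Pr)2, DME, −78 to −20 °C
Reagents that add atoms: isopropyldiphenylsulfonium tetrafluoroborate CC(C)[S+](c1ccccc1)c1ccccc1.F[B-](F)(F)F
Why: Corey–Chaykovsky cyclopropanation with diphenylsulfonium isopropylide (conjugate addition at C7, then 3-exo-tet closure by the ring-B enolate at C5) places C6 with both methyl groups across C5–C7 from the face opposite ring B, the two new stereocentres being erased again in step 8.

Step 8
Reactants: 9 gem-dimethylcyclopropyl silyl enol ether
Product: 12 cis-fused 1,5,5,9-tetramethyl-2,3,4a,5,9,9a-hexahydro-1H-benzo[7]annulene-4,8-dione, via cyclopropyl ketone enolate 10 (not isolated), via ring-opened enolate 11 (not isolated)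
Conditions: Bu4NF, THF, −78 to −40 °C; AcOH, −78 °C
Reagents that add atoms: none
Why: Fluoride cleaves the Si–O bond and releases regiospecifically the C8=C9 enolate 10, whose α-carbon C8 is bonded to cyclopropane carbon C7; the enolate electrons form the C7=C8 bond, the C5–C7 cyclopropane bond breaks and the charge arrives at C5 as the ring-B (C11) enolate 11, a strain-driven homo-retro-Michael (vinylogous E1cB) fragmentation of the same type as the classical base-mediated opening of carenone to eucarvone. No ring-closing bond is made: the six-membered ring A becomes the seven-membered ring by scission of the zero-atom bridge of its bicyclo[4.1.0] unit, which inserts C6 with its two methyl groups between C5 and C7 and unveils the C7=C8–C9=O enone. Only C5–C7 can open, because only that cleavage gives a carbonyl-stabilised carbanion (C5–C6 or C6–C7 scission would leave an unstabilised one), and the silyl mask guarantees that the enolate is formed at C8 and not at C10. The one new stereocentre, C5, should be set by kinetic protonation of 11 on the face opposite the pseudo-axial C4–C10 bond (A1,2 strain), giving the cis ring fusion that step 12 requires. The step needs this cis selectivity and the absence of enolate equilibration, which the aprotic medium and the cold acetic acid quench are meant to secure.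

Step 9
Reactants: 12 cis-fused enedione
Product: 13 1,5,5,9-tetramethyl-8-oxo-2,4a,5,8,9,9a-hexahydro-1H-benzo[7]annulen-4-yl trifluoromethanesulfonate
Conditions: KN(SiMe3)2, THF, −78 °C; PhNTf2, −78 to 0 °C
Reagents that add atoms: N-phenylbis(trifluoromethanesulfonimide) O=S(=O)(N(c1ccccc1)S(=O)(=O)C(F)(F)F)C(F)(F)F
Why: Kinetic deprotonation at the only unhindered α-methylene (C1) of the ring-B ketone, the ring-fusion α-hydrogen being shielded by the adjacent quaternary C6 and the enone α′-hydrogen being a methine, followed by O-sulfonylation gives the less substituted enol triflate.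

Step 10
Reactants: 13 enol triflate
Product: 14 1,5,5,9-tetramethyl-1,2,4a,5,9,9a-hexahydro-8H-benzo[7]annulen-8-one
Conditions: Pd(OAc)2 (5 mol%), PPh3, Bu3N, HCO2H, DMF, 60 °C
Reagents that add atoms: none
Why: Palladium-catalysed formate reduction of the enol triflate (oxidative addition, decarboxylative hydride transfer, reductive elimination) gives the C1=C11 alkene and leaves the enone untouched.

Step 11
Reactants: 14 dienone
Product: 15 3,4-epoxide of 14 with the oxirane trans to the C6 gem-dimethyl carbon and to the C4–C10 bond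
Conditions: m-CPBA, CH2Cl2, 0 °C
Reagents that add atoms: 3-chloroperoxybenzoic acid OOC(=O)c1cccc(Cl)c1
Why: Prilezhaev epoxidation of the electron-rich isolated cis-alkene in preference to the enone, the peracid approaching the face opposite the allylic quaternary C6 and the axial C4–C10 bond.

Step 12
Reactants: 15 epoxy enone
Product: 16 1-hydroxylongipin-7-en-9-one (hydroxyl trans to C10)
Conditions: LiN(i-Pr)2, THF, −78 to 25 °C; H2O
Reagents that add atoms: none
Why: Intramolecular 4-exo-tet epoxide opening by the cross-conjugated dienolate (keto-epoxide cyclisation), in which α′-deprotonation at C10 is the only possibility because C6 is quaternary and the axial C10 attacks C11 trans-diaxially with inversion, setting the quaternary C10 and C11 and leaving the oxygen on C1.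

Step 13
Reactants: 16 tricyclic hydroxy enone
Product: 18 longipina-2,7-diene-1,9-dione, via longipin-7-ene-1,9-dione 17 (not isolated)
Conditions: 2-iodoxybenzoic acid (3.5 equiv), DMSO, 25 to 80 °C
Reagents that add atoms: none
Why: 2-Iodoxybenzoic acid oxidises the alcohol to the ketone and then dehydrogenates it through its enol, which can form only toward C2 because C11 is a bridgehead (Bredt's rule), so the C2=C3 enone arises regiospecifically and the C3 stereocentre disappears.

Step 14
Reactants: 18 tricyclic bis-enone
Product: 20 7-hydroxylongipin-2-ene-1,9-dione (C7 configured as in the target), via 7-(pinacolboryl)longipin-2-ene-1,9-dione 19 (not isolated)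
Conditions: B2pin2, CuCl (5 mol%), NaOt-Bu, chiral SEGPHOS-type bisphosphine (antipode chosen for the required face), MeOH, THF, 25 °C; then H2O2, pH 8 buffer, 0 °C
Reagents that add atoms: bis(pinacolato)diboron CC1(C)OB(OC1(C)C)B1OC(C)(C)C(C)(C)O1 (boron carried in 19); hydrogen peroxide OO
Why: Copper-catalysed conjugate borylation of the disubstituted ring-A enone (the β,β-disubstituted ring-B enone should stay inert) with ligand-controlled facial selectivity sets C7, the tricyclic core being nearly mirror-symmetric about the plane through C6–C10 so that substrate bias is small, and C–B oxidation proceeds with retention.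

Step 15
Reactants: 20 β-hydroxy ketone
Product: 21 7,9-dihydroxylongipin-2-en-1-one (7,9-anti)
Conditions: Me4NBH(OAc)3, MeCN/AcOH, −30 °C
Reagents that add atoms: none
Why: Evans–Saksena reduction, in which the C7 alkoxy(acetoxy)borohydride delivers hydride intramolecularly to C9 to give the 1,3-anti diol while the unactivated ring-B enone is not reduced.

Step 16
Reactants: 21 anti diol
Product: 22 7-hydroxy-9-(3-methylbutanoyloxy)longipin-2-en-1-one
Conditions: (i-BuCO)2O (1.05 equiv), pyridine, DMAP (cat.), CH2Cl2, −20 °C
Reagents that add atoms: isovaleric anhydride CC(C)CC(=O)OC(=O)CC(C)C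
Why: Kinetic monoacylation should select the C9 hydroxyl, whose neighbour C10 has its substituents tied back in the cyclobutane, over the C7 hydroxyl flanked by the gem-dimethyl carbon.

Step 17
Reactants: 22 mono-isovalerate
Product: 23 target CNP0240547.2 (7-angeloyloxy-9-isovaleroyloxylongipin-2-en-1-one)
Conditions: angelic acid, 2,4,6-Cl3C6H2COCl, Et3N, toluene, 25 °C; then 22, 80 °C
Reagents that add atoms: angelic acid C/C=C(/C)C(=O)O
Why: Yamaguchi-type esterification through the mixed anhydride acylates the hindered C7 hydroxyl, the absence of a nucleophilic catalyst and the moderate temperature being chosen to keep the Z geometry of the angelate.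

**Compound list**

1 | 4-methylcyclohexanone | CC1CCC(=O)CC1 | starting material
2 | (R)-trimethyl[(4-methylcyclohex-1-en-1-yl)oxy]silane | C[Si](C)(C)OC1=CC[C@H](C)CC1 | intermediate
3 | (R)-4-methylcyclohex-2-en-1-one | O=C1C=C[C@H](C)CC1 | intermediate
4 | (E)-4-methoxybut-3-en-2-one | CO/C=C/C(C)=O | starting material
5 | (E)-1-methoxypent-1-en-3-one | CO/C=C/C(=O)CC | intermediate
6 | (1E,3Z)-3-(tert-butyldimethylsilyloxy)-1-methoxypenta-1,3-diene | C/C=C(/C=C/OC)O[Si](C)(C)C(C)(C)C | intermediate
7 | cis-fused endo Diels–Alder adduct, 6-(tert-butyldimethylsilyloxy)-8-methoxy-4,5-dimethyl-3,4,4a,5,8,8a-hexahydronaphthalen-1(2H)-one; 4-methyl trans to the C4a–C5 bond | CO[C@H]1C=C(O[Si](C)(C)C(C)(C)C)[C@@H](C)[C@H]2[C@H](C)CCC(=O)[C@@H]12 | intermediate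
8 | 6-(tert-butyldimethylsilyloxy)-4,5-dimethyl-3,4,4a,5-tetrahydronaphthalen-1(2H)-one | O=C1CC[C@@H](C)[C@@H]2[C@H](C)C(O[Si](C)(C)C(C)(C)C)=CC=C12 | intermediate
9 | gem-dimethylcyclopropane across C8–C8a of 8 (cyclopropane on the face opposite ring B), silyl enol ether retained | O=C1CC[C@@H](C)[C@@H]2[C@H](C)C(O[Si](C)(C)C(C)(C)C)=C[C@H]3C(C)(C)[C@@]123 | intermediate
10 | tetrabutylammonium enolate of the desilylated cyclopropyl diketone (not isolated) | O=C1CC[C@@H](C)[C@@H]2[C@H](C)C([O-])=C[C@H]3C(C)(C)[C@@]123.CCCC[N+](CCCC)(CCCC)CCCC | intermediate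
11 | tetrabutylammonium ring-B enolate of the ring-enlarged enedione (not isolated; methyl-bearing carbon next to the enone carbonyl undefined) | [O-]C1=C2C(C)(C)C=CC(=O)C(C)[C@H]2[C@H](C)CC1.CCCC[N+](CCCC)(CCCC)CCCC | intermediate
12 | cis-fused 1,5,5,9-tetramethyl-2,3,4a,5,9,9a-hexahydro-1H-benzo[7]annulene-4,8-dione (C9 epimers) | C1=CC(=O)C(C)[C@H]2[C@H](C)CCC(=O)[C@H]2C1(C)C | intermediate
13 | enol triflate of 12 at the ring-B ketone (C3=C4) | C1=CC(=O)C(C)[C@H]2[C@H](C)CC=C(OS(=O)(=O)C(F)(F)F)[C@H]2C1(C)C | intermediate
14 | cis-fused 1,5,5,9-tetramethyl-1,2,4a,5,9,9a-hexahydro-8H-benzo[7]annulen-8-one | C1=CC(=O)C(C)[C@H]2[C@H](C)CC=C[C@H]2C1(C)C | intermediate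
15 | 3,4-epoxide of 14, oxirane trans to the gem-dimethyl carbon | C1=CC(=O)C(C)[C@H]2[C@H](C)C[C@@H]3O[C@@H]3[C@H]2C1(C)C | intermediate
16 | 1-hydroxylongipin-7-en-9-one (tricyclic; hydroxyl trans to C10, C3 methyl as set in step 5) | C1=CC(=O)[C@@]2(C)[C@@H]3[C@@H](O)C[C@@H](C)[C@H]2[C@@H]3C1(C)C | intermediate
17 | longipin-7-ene-1,9-dione (not isolated) | C1=CC(=O)[C@@]2(C)[C@@H]3C(=O)C[C@@H](C)[C@H]2[C@@H]3C1(C)C | intermediate
18 | longipina-2,7-diene-1,9-dione | C1=CC(=O)[C@@]2(C)[C@@H]3C(=O)C=C(C)[C@H]2[C@@H]3C1(C)C | intermediate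
19 | 7-(4,4,5,5-tetramethyl-1,3,2-dioxaborolan-2-yl)longipin-2-ene-1,9-dione (not isolated) | CC1(C)OB(OC1(C)C)[C@@H]1CC(=O)[C@@]2(C)[C@@H]3C(=O)C=C(C)[C@H]2[C@@H]3C1(C)C | intermediate
20 | 7-hydroxylongipin-2-ene-1,9-dione (C7 as in the target) | O[C@@H]1CC(=O)[C@@]2(C)[C@@H]3C(=O)C=C(C)[C@H]2[C@@H]3C1(C)C | intermediate
21 | 7,9-dihydroxylongipin-2-en-1-one (7,9-anti, both as in the target) | O[C@@H]1C[C@@H](O)[C@@]2(C)[C@@H]3C(=O)C=C(C)[C@H]2[C@@H]3C1(C)C | intermediate
22 | 7-hydroxy-9-(3-methylbutanoyloxy)longipin-2-en-1-one | O[C@@H]1C[C@@H](OC(=O)CC(C)C)[C@@]2(C)[C@@H]3C(=O)C=C(C)[C@H]2[C@@H]3C1(C)C | intermediate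
23 | CNP0240547.2, 7-[(Z)-2-methylbut-2-enoyloxy]-9-(3-methylbutanoyloxy)longipin-2-en-1-one | C/C=C(/C)C(=O)O[C@@H]1C[C@@H](OC(=O)CC(C)C)[C@@]2(C)[C@@H]3C(=O)C=C(C)[C@H]2[C@@H]3C1(C)C | target

**Step count and risks**

Total steps: 17. Longest linear sequence: 15 steps (1, 2, 5–17); steps 3 and 4 make the diene.

The three steps most likely to fail:

Step 7. The ylide may add only sluggishly to the donor-substituted dienone, with competing carbonyl addition or enolisation of the ring-B ketone. The fallback sets out from 8 and returns at 12. Buffered HF·pyridine protonates the dienol ether at C8 to give 4,5-dimethyl-3,4,4a,5-tetrahydronaphthalene-1,6(2H,7H)-dione F1, in which the C8=C8a bond is conjugated to the ring-B ketone. 2-Diazopropane, which is not basic, then adds as a 1,3-dipole across that enone bond to give the 1-pyrazoline F2. Irradiation above 300 nm extrudes nitrogen to give the gem-dimethylcyclopropyl diketone F3. DBU in CH2Cl2 then triggers the same retro-Michael ring enlargement from the free diketone and delivers 12.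

Step 12. Four-membered ring closure may lose out to O-alkylation of the dienolate, 5-endo opening or base-induced isomerisation of the epoxide to an allylic alcohol. The fallback sets out from 14 and returns at 16. Dihydroxylation of the isolated alkene with catalytic OsO4 and N-methylmorpholine N-oxide from the open face gives the cis-diol F4. SO2Cl2 and pyridine convert it into the cyclic sulfate F5, a markedly stronger electrophile with the same leaving-group geometry at C11. LiN(i-Pr)2 then closes the C10–C11 bond to the lithium sulfate monoester F6, and acidic hydrolysis (cat. H2SO4, wet THF) gives 16.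

Step 16. The two hindered secondary hydroxyls may be discriminated poorly, giving mis- or over-acylation. The fallback sets out from 20 and returns at 22. An Evans–Tishchenko reaction of 20 with pent-4-enal and catalytic SmI2 reduces the C9 ketone anti and at the same time places a pent-4-enoate on the C7 oxygen, giving 7-(pent-4-enoyloxy)-9-hydroxylongipin-2-en-1-one F7. The only free hydroxyl (C9) is then acylated with isovaleric anhydride and DMAP to give the mixed diester F8. Iodine in wet THF removes the pentenoate by iodolactonisation and releases 22.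

Further compounds
F1 | step 7 | 4,5-dimethyl-3,4,4a,5-tetrahydronaphthalene-1,6(2H,7H)-dione | O=C1CC[C@@H](C)[C@@H]2[C@H](C)C(=O)CC=C12
F2 | step 7 | 1-pyrazoline from F1 and 2-diazopropane (N on C8a, CMe2 on C8) | O=C1CC[C@@H](C)[C@@H]2[C@H](C)C(=O)C[C@H]3C(C)(C)N=N[C@@]123
F3 | step 7 | gem-dimethylcyclopropyl diketone (desilylated 9) | O=C1CC[C@@H](C)[C@@H]2[C@H](C)C(=O)C[C@H]3C(C)(C)[C@@]123
F4 | step 12 | 3,4-cis-diol of 14, both hydroxyls trans to the gem-dimethyl carbon | C1=CC(=O)C(C)[C@H]2[C@H](C)C[C@H](O)[C@H](O)[C@H]2C1(C)C
F5 | step 12 | 3,4-cyclic sulfate of F4 | C1=CC(=O)C(C)[C@H]2[C@H](C)C[C@@H]3OS(=O)(=O)O[C@@H]3[C@H]2C1(C)C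
F6 | step 12 | lithium sulfate monoester of 16 | C1=CC(=O)[C@@]2(C)[C@@H]3[C@@H](OS(=O)(=O)[O-])C[C@@H](C)[C@H]2[C@@H]3C1(C)C.[Li+]
F7 | step 16 | 7-(pent-4-enoyloxy)-9-hydroxylongipin-2-en-1-one | C=CCCC(=O)O[C@@H]1C[C@@H](O)[C@@]2(C)[C@@H]3C(=O)C=C(C)[C@H]2[C@@H]3C1(C)C
F8 | step 16 | 7-(pent-4-enoyloxy)-9-(3-methylbutanoyloxy)longipin-2-en-1-one | C=CCCC(=O)O[C@@H]1C[C@@H](OC(=O)CC(C)C)[C@@]2(C)[C@@H]3C(=O)C=C(C)[C@H]2[C@@H]3C1(C)C
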